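Reagent is charged above both substrate and partner, so it looks like the plentiful one.

common to all: reagent 24.2 mM; time 3.0 d
- spring: substrate 22 mM (fed, over 15 h); partner 23.1 mM; all else is in the flask from the start; the feed brings no volume worth counting
- dusk: substrate 22 mM; partner 23.1 mM; everything together at the start
- winter: substrate 22 mM (fed, over 2.5 d); partner 23.1 mM; all else is in the flask from the start; the feed brings no volume worth counting
- noon: substrate 22 mM; partner 23.1 mM (fed, over 2.5 d); all else is in the flask from the start; the feed brings no volume worth counting

* the flask that comes out highest in amount of side product, in percent of the substrate charged; "all alike" if 1.5 percentage points covers them all (spring / dusk / winter / noon / all alike)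
* amount of side product at the end, in percent of the substrate charged, spring
* amount of side product at the end, in percent of the substrate charged, dusk
* amount of side product at the end, in percent of the substrate charged, winter
* amount of side product at the end, in percent of the substrate charged, noon

    substrate + reagent → open intermediate (k1 = 0.00274 /M/s)
    reagent + partner → second intermediate (k2 = 0.0259 /M/s)
    open intermediate + second intermediate ⇌ target (K3 = 240 /M, k3 = 0.00155 /M/s)
    substrate + open intermediate → side product (k4 = 1.03 × 10⁻⁴ /M/s)
    reagent + target → over-reaction product (k5 = 2.16 × 10⁻⁴ /M/s)

Yet two numbers seem to clash. In dusk, with the other concentrations as charged, the opening step alone gives substrate a half-life of 0.12 d, well inside the 3.0 d run, while the partner's step alone gives reagent a half-life of 0.32 h. Substrate seems bound to open, but its opener seems to leave first.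

The clash clears when I add up the claims. Substrate and partner together ask for 45.1 mM of reagent, and only 24.2 mM is there, so reagent is the limiting reagent. At the start of dusk, partner's rate stands to substrate's as 9.93 to one, which gives substrate about 2.22 mM of the reagent at that split. In spring and winter substrate arrives more slowly than partner takes reagent, so I put both below dusk.

Noon reverses this. Substrate's lifetime against reagent held at reagent's charge is 0.175 d, and that fits 14.3 times into the partner's 2.5 d feed. Substrate therefore opens first, and open intermediate builds up beside the substrate still waiting. Summing that overlap over time gives a factor 0.5, which cancels the two substrates each side product counts. The result is 3.42%. This is the side toll, the side step's constant times the substrate charge times substrate's lifetime against reagent held at charge. Noon's reagent thins as it works, so I take the toll as a first estimate for noon and expect the flask to end above it, and I commit to noon as highest.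

The forecast also names noon, on the ground that “Feeding the partner instead lets the substrate take most of the reagent”. It gives 2.2% for spring, 4.6% for dusk, 0.8% for winter and 14% for noon, a noon figure above my toll.

The flasks give 1.60% in spring, 4.66% in dusk, 0.685% in winter and 13.5% in noon, so noon is highest and the forecast held.

Noon ends at 3.95 times its toll, with reagent at 0% of its charge and substrate still at 15.7% after 3.00 d, which is not the toll's condition of reagent held at charge. The neighbour of noon with 97 mM of reagent has a substrate lifetime of 0.0435 d and so a toll of 0.853%. That neighbour ends with 42.2% of its reagent unused, substrate at 0%, and side product at 0.999%.

The constants were set for the occasion; the result is computed.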